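**Retrosynthetic overview**
1. Target 13 ⇒ C15–C5′ bond: the tertiary vinyl carbinol of 9 serves as the C15 allyl electrophile, and sulfone 11 supplies C5′ (the carbonyl-level carbon of the butenolide) as a carbanion; loss of sulfinate then gives the 15Z-ylidene.
2. Acid 9 ⇒ triol 3: the 4α-methyl (C18) is oxidised by 6α-alkoxy-radical 1,5-hydrogen transfer (nitrite photolysis), then oxime → lactol → acid.
3. Triol 3 ⇒ (+)-larixol 1 by Markovnikov radical hydration of the 8(17)-alkene, which sets C8.
4. Sulfone 11 ⇐ 5-hydroxy-4-methylfuran-2(5H)-one 10 + PhSO2H.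
5. Rings: no carbocycle is built. The trans-decalin comes intact from 1 and the furanone ring from 10; only a transient 18,6α-lactol ring is closed (step 3) and reopened (step 4). Labdane numbering is used for C1–C20, primed furanone numbering for the butenolide.

Assumption: (+)-larixol, the labdane diol of larch oleoresin, is taken as a catalogue chiral-pool starting material; its 13S centre becomes sp2 in step 6, so its configuration does not matter.

**Route**

Step 1
Reactants: 1 (+)-larixol, (13S)-labda-8(17),14-diene-6α,13-diol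
Product: 3 (13S)-labd-14-ene-6α,8α,13-triol, via 8α-hydroperoxide 2 (not isolated)
Conditions: Co(acac)2 (20 mol %), PhSiH3 (2.2 equiv), O2 (1 atm), THF, 0 °C → rt
Reagents that add atoms: dioxygen, `O=O`
Why: Mukaiyama hydration: cobalt-hydride hydrogen-atom transfer to C17 of the electron-rich 1,1-disubstituted alkene (the hindered vinyl group next to the quaternary carbinol reacts much more slowly) gives the tertiary C8 radical, which O2 traps on the α face, away from the axial C10 methyl, so that C8 is set as 8α-OH/8β-CH3 after the silane reduces the peroxide in situ.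

Step 2
Reactants: 3 (13S)-labd-14-ene-6α,8α,13-triol
Product: 6 (13S)-6α,8α,13-trihydroxylabd-14-en-18-al (E)-oxime, via 6α-nitrite ester 4 (not isolated), via 18-nitroso compound 5 (not isolated)
Conditions: t-BuONO (1.3 equiv), MeCN, 0 °C, dark; volatiles stripped; hν (Hg lamp, Pyrex), MeCN, 0 °C, N2; then iPrOH, 60 °C
Reagents that add atoms: tert-butyl nitrite, `CC(C)(C)ON=O`
Why: Barton nitrite photolysis: nitrosyl exchange occurs at the only secondary hydroxyl, and the 6α-alkoxy radical, whose oxygen lies about 2.5 Å from the peri 4α-methyl (both bonds equatorial and parallel), abstracts hydrogen from C18 through a six-membered transition state faster than it fragments; NO then recombines at C18 and the nitroso compound tautomerises to the oxime, which fixes C4 (oxidised carbon α, methyl β).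

Step 3
Reactants: 6 (13S)-6α,8α,13-trihydroxylabd-14-en-18-al (E)-oxime
Product: 8 (13S)-6α,18-epoxylabd-14-ene-8α,13,18-triol (18,6α-lactol, both C18 anomers), via hydroxy aldehyde 7 (not isolated)
Conditions: OHC–CO2H·H2O (3 equiv), NaOAc, THF–H2O, rt
Reagents that add atoms: water, `O`
Why: Oxime exchange (transoximation): hydroxylamine passes to the more electrophilic glyoxylic acid under mild buffered conditions that spare the tertiary allylic alcohol, and the freed neopentyl aldehyde is trapped by the peri 6α-hydroxyl as the five-membered lactol, with no skeletal stereocentre affected.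

Step 4
Reactants: 8 18,6α-lactol (reacting through its open form 7)
Product: 9 (13S)-6α,8α,13-trihydroxylabd-14-en-18-oic acid
Conditions: NaClO2, NaH2PO4, 2-methyl-2-butene, t-BuOH–H2O, 0 °C → rt; extraction at pH 4–5
Reagents that add atoms: sodium chlorite, `[Na+].[O-]Cl=O`
Why: Pinnick (Lindgren) oxidation: the strained lactol opens readily to aldehyde 7, which chlorous acid oxidises to the acid while 2-methyl-2-butene scavenges the hypochlorous acid, so the vinyl group and free alcohols survive and the hydroxy acid is kept open as in the target.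

Step 5
Reactants: 10 5-hydroxy-4-methylfuran-2(5H)-one (racemic)
Product: 11 4-methyl-5-(phenylsulfonyl)furan-2(5H)-one (racemic)
Conditions: PhSO2H (1.2 equiv), CaCl2, CH2Cl2, rt
Reagents that add atoms: benzenesulfinic acid, `O=S(O)c1ccccc1`
Why: Anomeric sulfone formation of the kind used for lactols: the pseudo-acid ionises to an acyloxycarbenium ion that sulfinic acid captures through sulfur at C5, giving a C5–H acidic sulfone that acts as a nucleophilic (acyl-anion) equivalent of the carbonyl-level carbon C5′.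

Step 6
Reactants: 9 (13S)-6α,8α,13-trihydroxylabd-14-en-18-oic acid; 11 4-methyl-5-(phenylsulfonyl)furan-2(5H)-one
Product: 13 (13E)-6α,8α-dihydroxy-15-[(Z)-3-methyl-5-oxofuran-2(5H)-ylidene]labd-13-en-18-oic acid (CNP0145461.1), via allylated sulfone 12 (not isolated)
Conditions: Pd(PPh3)4 (5 mol %), 11 (1.5 equiv), THF, 50 °C; then DBU (3 equiv), rt; citric acid work-up; reversed-phase chromatography
Reagents that add atoms: none
Why: Proposed new method: a dehydrative Tsuji–Trost allylation in which the acidic sulfone 11 and the substrate's own carboxylic acid activate the tertiary allylic hydroxyl, zerovalent palladium ionises it to the η3-allyl complex, and the soft sulfonyl-stabilised furanolate attacks the unhindered C15 terminus through C5′ (the carbon α to sulfur); DBU then expels benzenesulfinate from the anomeric position of 12 (Julia-type alkylation–elimination), an irreversible exit open only to the C5′ adduct, to give the conjugated ylidene, Z because an E substituent would clash with the ring 4′-methyl, while the syn η3-allyl isomer (larger chain syn) gives 13E only as the major isomer (estimated about 3:1, the 13Z isomer being removed by chromatography); the closest known reactions are palladium-catalysed allylation of sulfone-stabilised carbanions, direct allylation of acidic pronucleophiles with allylic alcohols, and sulfone alkylation–sulfinate elimination in polyene synthesis.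

**Compound list**
1 | (+)-larixol, (13S)-labda-8(17),14-diene-6α,13-diol | `C=C[C@@](C)(O)CC[C@@H]1[C@@]2(C)CCCC(C)(C)[C@@H]2[C@@H](O)CC1=C` | starting material
2 | (13S)-8α-hydroperoxylabd-14-ene-6α,13-diol (not isolated) | `C=C[C@@](C)(O)CC[C@@H]1[C@@]2(C)CCCC(C)(C)[C@@H]2[C@@H](O)C[C@@]1(C)OO` | intermediate
3 | (13S)-labd-14-ene-6α,8α,13-triol | `C=C[C@@](C)(O)CC[C@@H]1[C@@]2(C)CCCC(C)(C)[C@@H]2[C@@H](O)C[C@@]1(C)O` | intermediate
4 | (13S)-8α,13-dihydroxylabd-14-en-6α-yl nitrite (not isolated) | `C=C[C@@](C)(O)CC[C@@H]1[C@@]2(C)CCCC(C)(C)[C@@H]2[C@@H](ON=O)C[C@@]1(C)O` | intermediate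
5 | (13S)-18-nitrosolabd-14-ene-6α,8α,13-triol (not isolated) | `C=C[C@@](C)(O)CC[C@@H]1[C@@]2(C)CCC[C@@](C)(CN=O)[C@@H]2[C@@H](O)C[C@@]1(C)O` | intermediate
6 | (13S)-6α,8α,13-trihydroxylabd-14-en-18-al (E)-oxime | `C=C[C@@](C)(O)CC[C@@H]1[C@@]2(C)CCC[C@@](C)(/C=N/O)[C@@H]2[C@@H](O)C[C@@]1(C)O` | intermediate
7 | (13S)-6α,8α,13-trihydroxylabd-14-en-18-al (open form of 8, not isolated) | `C=C[C@@](C)(O)CC[C@@H]1[C@@]2(C)CCC[C@@](C)(C=O)[C@@H]2[C@@H](O)C[C@@]1(C)O` | intermediate
8 | (13S)-6α,18-epoxylabd-14-ene-8α,13,18-triol (18,6α-lactol, C18 anomers) | `C=C[C@@](C)(O)CC[C@@H]1[C@@]2(C)CCC[C@@](C)(C3O)[C@@H]2[C@@H](O3)C[C@@]1(C)O` | intermediate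
9 | (13S)-6α,8α,13-trihydroxylabd-14-en-18-oic acid (CO2H = C18, 4α) | `C=C[C@@](C)(O)CC[C@@H]1[C@@]2(C)CCC[C@@](C)(C(=O)O)[C@@H]2[C@@H](O)C[C@@]1(C)O` | intermediate
10 | 5-hydroxy-4-methylfuran-2(5H)-one (racemic) | `CC1=CC(=O)OC1O` | starting material
11 | 4-methyl-5-(phenylsulfonyl)furan-2(5H)-one (racemic) | `CC1=CC(=O)OC1S(=O)(=O)c1ccccc1` | intermediate
12 | (13E)-6α,8α-dihydroxy-15-[4′-methyl-2′-oxo-5′-(phenylsulfonyl)-2′,5′-dihydrofuran-5′-yl]labd-13-en-18-oic acid (C5′ epimers, not isolated) | `CC1=CC(=O)OC1(C/C=C(\C)CC[C@@H]2[C@@]3(C)CCC[C@@](C)(C(=O)O)[C@@H]3[C@@H](O)C[C@@]2(C)O)S(=O)(=O)c1ccccc1` | intermediate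
13 | (13E)-6α,8α-dihydroxy-15-[(Z)-3-methyl-5-oxofuran-2(5H)-ylidene]labd-13-en-18-oic acid (CNP0145461.1) | `CC1=CC(=O)O/C1=C\C=C(/C)CC[C@@H]1[C@@]2(C)CCC[C@@](C)(C(=O)O)[C@@H]2[C@@H](O)C[C@@]1(C)O` | target

**Step count and risks**

Total: 6 steps. Longest linear sequence: 5 steps (1 → 3 → 6 → 8 → 9 → 13); one further step makes reagent 11 from 10.

Step 6 is the most likely to fail. The ambident furanolate may react through C3′ instead of C5′, the 8α-hydroxyl may close the 8,13-ether on the allyl complex, and the 13E:13Z ratio is only moderate. The fallback sets out from 9 and comes back at 13. Catalytic Ph3SiOReO3 in Et2O transposes the tertiary allylic alcohol to the primary one, (13E)-6α,8α,15-trihydroxylabd-13-en-18-oic acid F5, with the E isomer enriched by chromatography. MnO2 in CH2Cl2 oxidises only this allylic alcohol to the enal (13E)-6α,8α-dihydroxy-15-oxolabd-13-en-18-oic acid F6. Wittig olefination of F6 with the stabilised ylide generated by Et3N from (3-methyl-5-oxo-2,5-dihydrofuran-2-yl)triphenylphosphonium bromide F7 (made from 10 and Ph3P·HBr in MeCN), followed by a trace of I2 to bring the new C15=C5′ bond to Z, gives 13. C5′ is still the nucleophile, but the bond is formed by carbonyl olefination, so only addition through C5′ can lead to product. This fallback does not improve the 13E:13Z ratio.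

Step 2 is the second risk. A tertiary hydroxyl may be nitrosated, and the alkoxy radical may cleave the C5–C6 bond instead of abstracting from C18. The fallback sets out from 3 and comes back at 8. TMSOTf and 2,6-lutidine give (13S)-6α,8α,13-tris(trimethylsilyloxy)labd-14-ene F2. K2CO3 in MeOH at 0 °C removes only the secondary silyl ether to leave (13S)-8α,13-bis(trimethylsilyloxy)labd-14-en-6α-ol F3. The hypoiodite reaction (Pb(OAc)4, I2, CaCO3, hν, cyclohexane, reflux; two consecutive 1,5-hydrogen transfers from C18) gives (13S)-18-iodo-6α,18-epoxy-8α,13-bis(trimethylsilyloxy)labd-14-ene F4. AgOAc in aqueous THF hydrolyses the α-iodo ether and TBAF removes both silyl groups to give lactol 8, so step 3 is skipped.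

Step 1 is the third risk. O2 may attack the β face of the C8 radical, and the vinyl group may be partly hydrated. The fallback sets out from 1 and comes back at 3. mCPBA with NaHCO3 in CH2Cl2 at 0 °C epoxidises only the more electron-rich 1,1-disubstituted alkene, from the α face, to give (13S)-8α,17-epoxylabd-14-ene-6α,13-diol F1. LiAlH4 in THF delivers hydride to the primary C17 and gives 3.

**Further compounds**
F1 | step 1 | (13S)-8α,17-epoxylabd-14-ene-6α,13-diol | `C=C[C@@](C)(O)CC[C@@H]1[C@@]2(C)CCCC(C)(C)[C@@H]2[C@@H](O)C[C@]13CO3`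
F2 | step 2 | (13S)-6α,8α,13-tris(trimethylsilyloxy)labd-14-ene | `C=C[C@@](C)(O[Si](C)(C)C)CC[C@@H]1[C@@]2(C)CCCC(C)(C)[C@@H]2[C@@H](O[Si](C)(C)C)C[C@@]1(C)O[Si](C)(C)C`
F3 | step 2 | (13S)-8α,13-bis(trimethylsilyloxy)labd-14-en-6α-ol | `C=C[C@@](C)(O[Si](C)(C)C)CC[C@@H]1[C@@]2(C)CCCC(C)(C)[C@@H]2[C@@H](O)C[C@@]1(C)O[Si](C)(C)C`
F4 | step 2 | (13S)-18-iodo-6α,18-epoxy-8α,13-bis(trimethylsilyloxy)labd-14-ene (C18 epimers) | `C=C[C@@](C)(O[Si](C)(C)C)CC[C@@H]1[C@@]2(C)CCC[C@@](C)(C3I)[C@@H]2[C@@H](O3)C[C@@]1(C)O[Si](C)(C)C`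
F5 | step 6 | (13E)-6α,8α,15-trihydroxylabd-13-en-18-oic acid | `OC/C=C(\C)CC[C@@H]1[C@@]2(C)CCC[C@@](C)(C(=O)O)[C@@H]2[C@@H](O)C[C@@]1(C)O`
F6 | step 6 | (13E)-6α,8α-dihydroxy-15-oxolabd-13-en-18-oic acid | `O=C/C=C(\C)CC[C@@H]1[C@@]2(C)CCC[C@@](C)(C(=O)O)[C@@H]2[C@@H](O)C[C@@]1(C)O`
F7 | step 6 | (3-methyl-5-oxo-2,5-dihydrofuran-2-yl)triphenylphosphonium bromide (racemic) | `CC1=CC(=O)OC1[P+](c1ccccc1)(c1ccccc1)c1ccccc1.[Br-]`
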